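The C12–O bond is the disconnection on which everything rests. In punaglandin 8 the C12 oxygen and the C8 side chain are cis on the cyclopentenone ring and C6 can be carried at the carboxyl level, so O12, C12, C8, C7 and C6 are treated as a γ-lactone cis-fused to the carbocycle. Iodolactonisation closes this lactone ring, forges the quaternary C12–O bond and a C11–iodine bond, and relays the C8 configuration to C12 in one operation. Its precursor is a cyclopent-2-enylacetic acid carrying the oct-2-ynyl chain on alkene carbon C12 and a C9 silyl ether trans to the acid arm. An Ireland–Claisen shift sets C8 beforehand, and convex-face hydroxylation of the bicycle sets C7 afterwards.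

Key step: step 10

Remark on the chemistry: prostanoid numbering is used throughout (C1 = ester carbon, C8–C12 = ring); the lipase is assumed to acylate the (R)-alcohol faster, as is general for 4-hydroxycyclopent-2-enones, and it is this (R)-series that leads to the target.

Step 1
Reactants: 1 furfural; 2 3-bromoprop-1-yne
Product: 4 rac-1-(furan-2-yl)but-3-yn-1-ol, via allenylzinc bromide 3 (not isolated)
Conditions: Zn dust, THF, 0 °C (2 added to Zn, then 1), then rt; then sat. aq. NH4Cl
Reagents that add atoms: none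
Why: Barbier-type propargylation, in which the allenylzinc species adds to the aldehyde through a cyclic SE2′ transition state and therefore delivers the homopropargylic alcohol; the carbinol centre is formed racemic, which is harmless because step 3 destroys it.

Step 2
Reactants: 4 rac-1-(furan-2-yl)but-3-yn-1-ol; 5 1-bromopentane
Product: 7 rac-1-(furan-2-yl)non-3-yn-1-ol, via dilithium dianion 6 (not isolated)
Conditions: n-BuLi (2.1 equiv), THF, −78 → −20 °C; then 5, DMPU, −20 °C → rt; then H2O
Reagents that add atoms: none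
Why: Acetylide alkylation (SN2) of the alkoxide–acetylide dianion, in which the sp carbanion is far more reactive toward a primary bromide than the hindered lithium alkoxide, so C–C bond formation should outrun O-alkylation.

Step 3
Reactants: 7 rac-1-(furan-2-yl)non-3-yn-1-ol
Product: 9 rac-4-hydroxy-2-(oct-2-yn-1-yl)cyclopent-2-en-1-one, via trans 5-alkyl-4-hydroxy enone 8 (not isolated)
Conditions: KH2PO4/H3PO4 buffer (pH 4), dioxane/H2O, reflux; then K2HPO4 to pH 8, 80 °C
Reagents that add atoms: water, O
Why: Piancatelli rearrangement, in which acid-induced loss of the carbinol hydroxyl, water addition to the furan, ring opening and conrotatory 4π electrocyclisation give the trans 4-hydroxy-5-alkyl enone, which at pH 8 isomerises to the more substituted and thermodynamically preferred 2-alkyl-4-hydroxy enone while the internal alkyne is a spectator.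

Step 4
Reactants: 9 rac-4-hydroxy-2-(oct-2-yn-1-yl)cyclopent-2-en-1-one
Product: 10 (1R)-3-(oct-2-yn-1-yl)-4-oxocyclopent-2-en-1-yl acetate
Conditions: immobilised Burkholderia cepacia lipase, vinyl acetate, MTBE, 30 °C, stopped short of half conversion; chromatography
Reagents that add atoms: vinyl acetate, CC(=O)OC=C
Why: Lipase-catalysed kinetic resolution by irreversible transesterification, in which the (R)-carbinol is acylated faster, so the (R)-acetate should be obtained in high enantiomeric purity while the slow (S)-alcohol is separated.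

Step 5
Reactants: 10 (1R)-3-(oct-2-yn-1-yl)-4-oxocyclopent-2-en-1-yl acetate
Product: 11 (4R)-4-hydroxy-2-(oct-2-yn-1-yl)cyclopent-2-en-1-one
Conditions: Burkholderia cepacia lipase, KH2PO4/K2HPO4 buffer (pH 7), acetone, 30 °C
Reagents that add atoms: none
Why: Enzymatic ester hydrolysis at neutral pH cleaves the acetate without the β-elimination that hydroxide or alkoxide would trigger in a 4-acyloxycyclopentenone, and the same (R)-preference should raise the enantiomeric purity a second time.

Step 6
Reactants: 11 (4R)-4-hydroxy-2-(oct-2-yn-1-yl)cyclopent-2-en-1-one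
Product: 12 (4R)-4-(tert-butyldimethylsilyloxy)-2-(oct-2-yn-1-yl)cyclopent-2-en-1-one
Conditions: TBSCl, imidazole, DMF, 0 °C → rt
Reagents that add atoms: tert-butyldimethylsilyl chloride, CC(C)(C)[Si](C)(C)Cl
Why: Standard silyl ether formation with a silyl chloride and imidazole, a base mild enough not to endanger the β-oxygenated enone.

Step 7
Reactants: 12 (4R)-4-(tert-butyldimethylsilyloxy)-2-(oct-2-yn-1-yl)cyclopent-2-en-1-one
Product: 13 (1S,4R)-4-(tert-butyldimethylsilyloxy)-2-(oct-2-yn-1-yl)cyclopent-2-en-1-ol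
Conditions: NaBH4, CeCl3·7H2O, MeOH, −78 °C
Reagents that add atoms: none
Why: Luche reduction, in which the cerium-modified borohydride attacks only the carbonyl carbon and does so from the face opposite the C9 silyloxy group, setting the new C11 carbinol cis to that group.

Step 8
Reactants: 13 (1S,4R)-4-(tert-butyldimethylsilyloxy)-2-(oct-2-yn-1-yl)cyclopent-2-en-1-ol
Product: 14 (1R,4R)-4-(tert-butyldimethylsilyloxy)-2-(oct-2-yn-1-yl)cyclopent-2-en-1-yl acetate
Conditions: AcOH, PPh3, DIAD, toluene, 0 °C → rt
Reagents that add atoms: acetic acid, CC(=O)O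
Why: Mitsunobu reaction, in which acetate displaces the phosphine-activated allylic hydroxyl in an SN2 process, so C11 is inverted and the ester ends up trans to the C9 silyl ether.

Step 9
Reactants: 14 (1R,4R)-4-(tert-butyldimethylsilyloxy)-2-(oct-2-yn-1-yl)cyclopent-2-en-1-yl acetate
Product: 17 2-[(1R,5R)-5-(tert-butyldimethylsilyloxy)-2-(oct-2-yn-1-yl)cyclopent-2-en-1-yl]acetic acid, via silyl ketene acetal 15 (not isolated), via trimethylsilyl ester 16 (not isolated)
Conditions: LiN(i-Pr)2, Me3SiCl, Et3N, THF, −78 °C; then 60 °C; then H2O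
Reagents that add atoms: none
Why: Ireland–Claisen rearrangement, in which the acetate enolate is trapped on oxygen and the ketene acetal undergoes a suprafacial [3,3] shift on the ring face that carried the C11 oxygen, so the C7–C8 bond forms trans to the C9 silyl ether, C8 is set by 1,3-chirality transfer and the alkene moves to C11=C12.

Step 10
Reactants: 17 2-[(1R,5R)-5-(tert-butyldimethylsilyloxy)-2-(oct-2-yn-1-yl)cyclopent-2-en-1-yl]acetic acid
Product: 18 (3aS,4R,6S,6aS)-4-(tert-butyldimethylsilyloxy)-6-iodo-6a-(oct-2-yn-1-yl)hexahydro-2H-cyclopenta[b]furan-2-one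
Conditions: I2, KI, NaHCO3, THF/H2O, 0 °C, dark; then aq. Na2S2O3
Reagents that add atoms: iodine, II
Why: Iodine reversibly forms an iodonium ion on the C11=C12 alkene and the carboxylate tethered through C7 opens it at C12 in an anti sense, creating the C12–O bond and the C11–iodine bond in one event. The closest known reaction type is the iodolactonisation of cyclopent-2-enylacetic acids to cis-fused γ-lactones. The lactone ring closes in the 5-exo mode at the more substituted alkene carbon, whereas the 6-endo alternative at C11 would be anti-Markovnikov and would give a strained bridged δ-lactone. C12 is controlled by the existing C8 centre, because the short tether can reach only the alkene face on which the C8 arm sits and so enforces cis fusion, and C11 follows from anti addition, which places iodide trans to the lactone oxygen. The step needs chemoselectivity for the ring alkene over the side-chain alkyne and regioselectivity for C12: the internal alkyne reacts with iodine far more slowly and has no carboxylate within reach, and C12 is both the tertiary and the 5-exo terminus.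

Step 11
Reactants: 18 (3aS,4R,6S,6aS)-4-(tert-butyldimethylsilyloxy)-6-iodo-6a-(oct-2-yn-1-yl)hexahydro-2H-cyclopenta[b]furan-2-one
Product: 19 (3aS,4R,6aR)-4-(tert-butyldimethylsilyloxy)-6a-(oct-2-yn-1-yl)-3,3a,4,6a-tetrahydro-2H-cyclopenta[b]furan-2-one
Conditions: DBU, toluene, 80 °C
Reagents that add atoms: none
Why: E2 dehydrohalogenation with an amidine base, in which C12 is quaternary, so only the C10 hydrogen anti-periplanar to iodide can be removed and the alkene must form at C10=C11.

Step 12
Reactants: 19 (3aS,4R,6aR)-4-(tert-butyldimethylsilyloxy)-6a-(oct-2-yn-1-yl)-3,3a,4,6a-tetrahydro-2H-cyclopenta[b]furan-2-one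
Product: 21 (3R,3aS,4R,6aR)-4-(tert-butyldimethylsilyloxy)-3-hydroxy-6a-(oct-2-yn-1-yl)-3,3a,4,6a-tetrahydro-2H-cyclopenta[b]furan-2-one, via potassium enolate 20 (not isolated)
Conditions: KN(SiMe3)2, THF, −78 °C; then 3-phenyl-2-(phenylsulfonyl)oxaziridine, −78 °C; then AcOH
Reagents that add atoms: 3-phenyl-2-(phenylsulfonyl)oxaziridine, O=S(=O)(c1ccccc1)N1OC1c1ccccc1
Why: Electrophilic α-hydroxylation of a lactone enolate with an N-sulfonyloxaziridine, in which the enolate of the cis-fused bicycle is open only on its convex face (the face of H8, opposite the cyclopentene ring), so oxygen is delivered there and C7 is set in the configuration the target needs.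

Step 13
Reactants: 21 (3R,3aS,4R,6aR)-4-(tert-butyldimethylsilyloxy)-3-hydroxy-6a-(oct-2-yn-1-yl)-3,3a,4,6a-tetrahydro-2H-cyclopenta[b]furan-2-one
Product: 22 (3R,3aS,4R,6aR)-4-(tert-butyldimethylsilyloxy)-6a-(oct-2-yn-1-yl)-3,3a,4,6a-tetrahydro-2H-cyclopenta[b]furan-2,3-diol (lactol, anomer mixture)
Conditions: i-Bu2AlH (2.3 equiv), CH2Cl2, −78 °C; then aq. KNaC4H4O6
Reagents that add atoms: none
Why: Partial lactone reduction, in which the first equivalent of hydride reagent deprotonates the hydroxyl, the second adds once to the carbonyl and the aluminium hemiacetal persists at low temperature, so work-up should release the lactol and not the diol.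

Step 14
Reactants: 22 lactol from step 13; 23 (4-carboxybutyl)triphenylphosphonium bromide
Product: 25 (5Z,7S)-7-[(1S,2R,5R)-5-(tert-butyldimethylsilyloxy)-2-hydroxy-2-(oct-2-yn-1-yl)cyclopent-3-en-1-yl]-7-hydroxyhept-5-enoic acid, via potassium ylide carboxylate 24 (not isolated)
Conditions: 23 (excess), KN(SiMe3)2 (2 equiv per 23), THF, 0 °C; then 22, −20 °C → rt; then dilute aq. HCl to pH 4
Reagents that add atoms: none
Why: Wittig olefination of a lactol (a masked aldehyde) with a salt-free non-stabilised potassium ylide, which is kinetically Z-selective, the excess ylide compensating for the acidic hydroxyls while C7 is not touched.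

Step 15
Reactants: 25 acid from step 14
Product: 26 methyl (5Z,7S)-7-[(1S,2R,5R)-5-(tert-butyldimethylsilyloxy)-2-hydroxy-2-(oct-2-yn-1-yl)cyclopent-3-en-1-yl]-7-hydroxyhept-5-enoate
Conditions: Me3SiCHN2, toluene/MeOH, 0 °C
Reagents that add atoms: (trimethylsilyl)diazomethane, C[Si](C)(C)C=[N+]=[N-]
Why: Carboxylic acid methylation by a diazoalkane, in which only the acid is acidic enough to protonate the reagent, so the alcohols and the silyl ether stay untouched.

Step 16
Reactants: 26 methyl ester from step 15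
Product: 27 methyl (5Z,7S)-7-acetoxy-7-[(1S,2R,5R)-5-(tert-butyldimethylsilyloxy)-2-hydroxy-2-(oct-2-yn-1-yl)cyclopent-3-en-1-yl]hept-5-enoate
Conditions: Ac2O, pyridine, DMAP (cat.), CH2Cl2, 0 °C
Reagents that add atoms: acetic anhydride, CC(=O)OC(C)=O
Why: Nucleophile-catalysed acylation, in which the secondary allylic C7 hydroxyl reacts while the tertiary C12 hydroxyl is too hindered under these mild conditions.

Step 17
Reactants: 27 C7 acetate from step 16
Product: 28 methyl (5Z,7S)-7-acetoxy-7-[(1R,2R,5R)-2,5-dihydroxy-2-(oct-2-yn-1-yl)cyclopent-3-en-1-yl]hept-5-enoate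
Conditions: HF·pyridine, pyridine/THF, 0 °C → rt
Reagents that add atoms: none
Why: Fluoride-mediated silyl ether cleavage under buffered, mildly acidic conditions, chosen over basic fluoride sources to prevent migration of the C7 acetyl group to the freed C9 hydroxyl.

Step 18
Reactants: 28 diol from step 17
Product: 29 10,11-epoxide of 28 with the epoxide oxygen on the face of the C9 hydroxyl
Conditions: VO(acac)2 (cat.), t-BuOOH, CH2Cl2, 0 °C → rt
Reagents that add atoms: tert-butyl hydroperoxide, CC(C)(C)OO
Why: Hydroxyl-directed epoxidation by a vanadium alkylperoxide, in which only the ring alkene is allylic to a free hydroxyl (C9–OH and C12–OH), the C5=C6 alkene is remote from both and flanked by an acetate, and the alkyne is inert; either epoxide face is acceptable because C10 and C11 lose their configuration in step 21.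

Step 19
Reactants: 29 epoxy diol from step 18
Product: 30 (14Z)-alkene corresponding to 29 (oct-2-ynyl chain reduced to (2Z)-oct-2-enyl)
Conditions: H2 (1 atm), Pd on CaCO3 poisoned with Pb(OAc)2, quinoline, EtOAc, rt
Reagents that add atoms: none
Why: Lindlar-type semi-hydrogenation, in which syn delivery of hydrogen on the lead-poisoned palladium surface gives the Z-alkene and stops there, while the epoxide, the esters and the existing alkene should not be reduced.

Step 20
Reactants: 30 epoxy diol with both Z-alkenes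
Product: 31 10,11-epoxy 9-ketone corresponding to 30
Conditions: Dess–Martin periodinane, CH2Cl2, 0 °C → rt
Reagents that add atoms: none
Why: Periodinane oxidation of a secondary alcohol under non-basic conditions, so that the β-acetoxy ketone which is formed is never exposed to base and the tertiary alcohol cannot react.

Step 21
Reactants: 31 epoxy ketone from step 20
Product: 33 punaglandin 8, via trans chlorohydrin 32 (not isolated)
Conditions: HCl (anhydrous, in dioxane), CHCl3, 0 °C
Reagents that add atoms: hydrogen chloride, Cl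
Why: Hydrogen halide opening of an α,β-epoxy ketone followed by dehydration, in which chloride attacks C10 (activated by the adjacent carbonyl, while C11 is shielded by the quaternary C12) and the α-chloro-β-hydroxy ketone loses water through its enol to give the 2-chloro enone, erasing both epoxide stereocentres.

Compound list
1 | furfural | O=Cc1ccco1 | starting material
2 | 3-bromoprop-1-yne | C#CCBr | starting material
3 | bromo(propa-1,2-dien-1-yl)zinc (allenylzinc bromide) | C=C=C[Zn]Br | intermediate
4 | rac-1-(furan-2-yl)but-3-yn-1-ol | OC(CC#C)c1ccco1 | intermediate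
5 | 1-bromopentane | CCCCCBr | starting material
6 | dilithium alkoxide–acetylide of 4 | [Li+].[Li+].[O-]C(CC#[C-])c1ccco1 | intermediate
7 | rac-1-(furan-2-yl)non-3-yn-1-ol | CCCCCC#CCC(O)c1ccco1 | intermediate
8 | rac-trans-4-hydroxy-5-(oct-2-yn-1-yl)cyclopent-2-en-1-one (one enantiomer drawn) | O=C1C=C[C@@H](O)[C@@H]1CC#CCCCCC | intermediate
9 | rac-4-hydroxy-2-(oct-2-yn-1-yl)cyclopent-2-en-1-one | O=C1CC(O)C=C1CC#CCCCCC | intermediate
10 | (1R)-3-(oct-2-yn-1-yl)-4-oxocyclopent-2-en-1-yl acetate | O=C1C[C@@H](OC(C)=O)C=C1CC#CCCCCC | intermediate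
11 | (4R)-4-hydroxy-2-(oct-2-yn-1-yl)cyclopent-2-en-1-one | O=C1C[C@@H](O)C=C1CC#CCCCCC | intermediate
12 | (4R)-4-(tert-butyldimethylsilyloxy)-2-(oct-2-yn-1-yl)cyclopent-2-en-1-one | O=C1C[C@@H](O[Si](C)(C)C(C)(C)C)C=C1CC#CCCCCC | intermediate
13 | (1S,4R)-4-(tert-butyldimethylsilyloxy)-2-(oct-2-yn-1-yl)cyclopent-2-en-1-ol (cis) | O[C@H]1C[C@@H](O[Si](C)(C)C(C)(C)C)C=C1CC#CCCCCC | intermediate
14 | (1R,4R)-4-(tert-butyldimethylsilyloxy)-2-(oct-2-yn-1-yl)cyclopent-2-en-1-yl acetate (trans) | CC(=O)O[C@@H]1C[C@@H](O[Si](C)(C)C(C)(C)C)C=C1CC#CCCCCC | intermediate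
15 | trimethylsilyl ketene acetal of 14 | C=C(O[Si](C)(C)C)O[C@@H]1C[C@@H](O[Si](C)(C)C(C)(C)C)C=C1CC#CCCCCC | intermediate
16 | trimethylsilyl ester of 17 | C[Si](C)(C)OC(=O)C[C@@H]1C(CC#CCCCCC)=CC[C@H]1O[Si](C)(C)C(C)(C)C | intermediate
17 | 2-[(1R,5R)-5-(tert-butyldimethylsilyloxy)-2-(oct-2-yn-1-yl)cyclopent-2-en-1-yl]acetic acid | OC(=O)C[C@@H]1C(CC#CCCCCC)=CC[C@H]1O[Si](C)(C)C(C)(C)C | intermediate
18 | (3aS,4R,6S,6aS)-4-(tert-butyldimethylsilyloxy)-6-iodo-6a-(oct-2-yn-1-yl)hexahydro-2H-cyclopenta[b]furan-2-one | O=C1C[C@H]2[C@H](O[Si](C)(C)C(C)(C)C)C[C@H](I)[C@@]2(CC#CCCCCC)O1 | intermediate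
19 | (3aS,4R,6aR)-4-(tert-butyldimethylsilyloxy)-6a-(oct-2-yn-1-yl)-3,3a,4,6a-tetrahydro-2H-cyclopenta[b]furan-2-one | O=C1C[C@H]2[C@H](O[Si](C)(C)C(C)(C)C)C=C[C@@]2(CC#CCCCCC)O1 | intermediate
20 | potassium enolate of 19 | [K+].[O-]C1=C[C@H]2[C@H](O[Si](C)(C)C(C)(C)C)C=C[C@@]2(CC#CCCCCC)O1 | intermediate
21 | (3R,3aS,4R,6aR)-4-(tert-butyldimethylsilyloxy)-3-hydroxy-6a-(oct-2-yn-1-yl)-3,3a,4,6a-tetrahydro-2H-cyclopenta[b]furan-2-one | O=C1[C@H](O)[C@H]2[C@H](O[Si](C)(C)C(C)(C)C)C=C[C@@]2(CC#CCCCCC)O1 | intermediate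
22 | (3R,3aS,4R,6aR)-4-(tert-butyldimethylsilyloxy)-6a-(oct-2-yn-1-yl)-3,3a,4,6a-tetrahydro-2H-cyclopenta[b]furan-2,3-diol (lactol, anomer mixture) | OC1[C@H](O)[C@H]2[C@H](O[Si](C)(C)C(C)(C)C)C=C[C@@]2(CC#CCCCCC)O1 | intermediate
23 | (4-carboxybutyl)triphenylphosphonium bromide | [Br-].OC(=O)CCCC[P+](c1ccccc1)(c1ccccc1)c1ccccc1 | starting material
24 | potassium 5-(triphenylphosphoranylidene)pentanoate | [K+].[O-]C(=O)CCCC=P(c1ccccc1)(c1ccccc1)c1ccccc1 | intermediate
25 | (5Z,7S)-7-[(1S,2R,5R)-5-(tert-butyldimethylsilyloxy)-2-hydroxy-2-(oct-2-yn-1-yl)cyclopent-3-en-1-yl]-7-hydroxyhept-5-enoic acid | CCCCCC#CC[C@@]1(O)C=C[C@@H](O[Si](C)(C)C(C)(C)C)[C@@H]1[C@H](/C=C\CCCC(=O)O)O | intermediate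
26 | methyl ester of 25 | CCCCCC#CC[C@@]1(O)C=C[C@@H](O[Si](C)(C)C(C)(C)C)[C@@H]1[C@H](/C=C\CCCC(=O)OC)O | intermediate
27 | methyl (5Z,7S)-7-acetoxy-7-[(1S,2R,5R)-5-(tert-butyldimethylsilyloxy)-2-hydroxy-2-(oct-2-yn-1-yl)cyclopent-3-en-1-yl]hept-5-enoate | CCCCCC#CC[C@@]1(O)C=C[C@@H](O[Si](C)(C)C(C)(C)C)[C@@H]1[C@H](/C=C\CCCC(=O)OC)OC(C)=O | intermediate
28 | methyl (5Z,7S)-7-acetoxy-7-[(1R,2R,5R)-2,5-dihydroxy-2-(oct-2-yn-1-yl)cyclopent-3-en-1-yl]hept-5-enoate | CCCCCC#CC[C@@]1(O)C=C[C@@H](O)[C@@H]1[C@H](/C=C\CCCC(=O)OC)OC(C)=O | intermediate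
29 | 10,11-epoxide of 28, epoxide oxygen cis to the C9 hydroxyl | CCCCCC#CC[C@@]1(O)[C@H]2O[C@H]2[C@@H](O)[C@@H]1[C@H](/C=C\CCCC(=O)OC)OC(C)=O | intermediate
30 | (14Z)-alkene from 29 (10,11-epoxy-9,12-diol 7-acetate with 5Z and 14Z alkenes) | CCCCC/C=C\C[C@@]1(O)[C@H]2O[C@H]2[C@@H](O)[C@@H]1[C@H](/C=C\CCCC(=O)OC)OC(C)=O | intermediate
31 | 10,11-epoxy 9-ketone from 30 | CCCCC/C=C\C[C@@]1(O)[C@H]2O[C@H]2C(=O)[C@@H]1[C@H](/C=C\CCCC(=O)OC)OC(C)=O | intermediate
32 | 10-chloro-11-hydroxy 9-ketone, chlorine anti to the C11 hydroxyl | CCCCC/C=C\C[C@@]1(O)[C@@H](O)[C@H](Cl)C(=O)[C@@H]1[C@H](/C=C\CCCC(=O)OC)OC(C)=O | intermediate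
33 | punaglandin 8, methyl (5Z,7S)-7-acetoxy-7-[(1R,2S)-4-chloro-2-hydroxy-2-[(2Z)-oct-2-en-1-yl]-5-oxocyclopent-3-en-1-yl]hept-5-enoate | CCCCC/C=C\C[C@@]1(O)C=C(Cl)C(=O)[C@@H]1[C@H](/C=C\CCCC(=O)OC)OC(C)=O | target

Total step count: 21. Longest linear sequence: 21 steps (1 to 33); 2, 5 and 23 are bought and enter directly.

Steps most likely to fail

Step 9 (Ireland–Claisen). The acetate enolate may fragment to ketene and alkoxide before it is silylated on oxygen, and the boat-like sigmatropic shift in the five-membered ring may be sluggish enough for decomposition of the ketene acetal to compete. The fallback sets out from 14 and comes back at 17. Methanolysis of 14 (K2CO3, MeOH, 0 °C) should give (1R,4R)-4-(tert-butyldimethylsilyloxy)-2-(oct-2-yn-1-yl)cyclopent-2-en-1-ol F1. Heating this with triethyl orthoacetate and catalytic propionic acid (140 °C, Johnson–Claisen rearrangement) should give, with the same suprafacial transfer, ethyl 2-[(1R,5R)-5-(tert-butyldimethylsilyloxy)-2-(oct-2-yn-1-yl)cyclopent-2-en-1-yl]acetate F2. Saponification with LiOH in THF/H2O then returns acid 17.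

Step 14 (Wittig on the free α-hydroxy lactol). The lactol has to open as a polyanion with an unprotected oxygen next to the aldehyde carbon, which may lead to incomplete olefination, erosion of Z-selectivity or base-induced epimerisation at C7. The fallback sets out from 21 and comes back at 25. Treatment of 21 with 2-methoxypropene and pyridinium p-toluenesulfonate should give (3R,3aS,4R,6aR)-4-(tert-butyldimethylsilyloxy)-3-[(2-methoxypropan-2-yl)oxy]-6a-(oct-2-yn-1-yl)-3,3a,4,6a-tetrahydro-2H-cyclopenta[b]furan-2-one F3. Reduction with i-Bu2AlH at −78 °C should give the corresponding lactol F4, and olefination with ylide 24 should give the 7-O-(2-methoxypropan-2-yl) ether of acid 25 F5. The mixed acetal should fall off in dilute aqueous acetic acid during work-up and release 25.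

Step 21 (chloro enone formation). Acid-promoted β-elimination of the C7 acetate or of the C12 hydroxyl may compete with the desired dehydration, or the sequence may stall after epoxide opening. The fallback sets out from 31 and comes back at 33. Buffered chloride opening (LiCl, AcOH, THF, rt) should allow the chlorohydrin 32 to be isolated. Sulfonylation of its secondary C11 hydroxyl (MsCl, Et3N, CH2Cl2, −30 °C) should give the C11 methanesulfonate of 32 F6. This should lose methanesulfonate in the same flask by an E1cB pathway, because the C10 hydrogen next to carbonyl and chlorine is the most acidic one, giving 33 without strong acid.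

Further compounds
F1 | step 9 | (1R,4R)-4-(tert-butyldimethylsilyloxy)-2-(oct-2-yn-1-yl)cyclopent-2-en-1-ol | O[C@@H]1C[C@@H](O[Si](C)(C)C(C)(C)C)C=C1CC#CCCCCC
F2 | step 9 | ethyl 2-[(1R,5R)-5-(tert-butyldimethylsilyloxy)-2-(oct-2-yn-1-yl)cyclopent-2-en-1-yl]acetate | CCOC(=O)C[C@@H]1C(CC#CCCCCC)=CC[C@H]1O[Si](C)(C)C(C)(C)C
F3 | step 14 | (3R,3aS,4R,6aR)-4-(tert-butyldimethylsilyloxy)-3-[(2-methoxypropan-2-yl)oxy]-6a-(oct-2-yn-1-yl)-3,3a,4,6a-tetrahydro-2H-cyclopenta[b]furan-2-one | O=C1[C@H](OC(C)(C)OC)[C@H]2[C@H](O[Si](C)(C)C(C)(C)C)C=C[C@@]2(CC#CCCCCC)O1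
F4 | step 14 | lactol from F3 (anomer mixture) | OC1[C@H](OC(C)(C)OC)[C@H]2[C@H](O[Si](C)(C)C(C)(C)C)C=C[C@@]2(CC#CCCCCC)O1
F5 | step 14 | 7-O-(2-methoxypropan-2-yl) ether of acid 25 | CCCCCC#CC[C@@]1(O)C=C[C@@H](O[Si](C)(C)C(C)(C)C)[C@@H]1[C@H](/C=C\CCCC(=O)O)OC(C)(C)OC
F6 | step 21 | C11 methanesulfonate of 32 | CCCCC/C=C\C[C@@]1(O)[C@@H](OS(C)(=O)=O)[C@H](Cl)C(=O)[C@@H]1[C@H](/C=C\CCCC(=O)OC)OC(C)=O
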